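The earlier runs and the new flask are calculated for substances that don't exist; the scatter is artificial.

Per litre rather than per cent, the two earlier runs show the same hole in their books.

| setting | Saturday's | Sunday's | flask |
|---|---|---|---|
| solid electrophile | 0.14 M | 0.22 M | 0.10 M |
| nucleophile | 1.8 equiv | 1.8 equiv | 1.80 equiv |
| free base | 1 equiv | 1 equiv | 1.00 equiv |
| protic impurity | 0.030 M | 0.030 M | 0.0300 M |
| remark | run made earlier | run made earlier |  |
| time |  |  | 15 h |

- Saturday's (time / h: solid electrophile / %, product / %): 1.00: 43, 10; 1.33: 38, 16; 2.00: 20, 24; 3.00: 3, 36; 5.00: 0, 57; 8.00: 0, 64; 12.0: 0, 70
- Sunday's (time / h: solid electrophile / %, product / %): 1.50: 54, 21; 3.00: 31, 38; 5.00: 9, 57; 6.00: 1, 66; 8.00: 0, 75; 10.0: 0, 75; 12.0: 0, 81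

(each reading ± 2 percentage points)

- the numbers in the tables scatter by 2 percentage points (one standard deviation)
- at the start none of the solid electrophile is in solution
- what has only dissolved of solid electrophile counts as not reacted
- the earlier runs do not show how much of nucleophile is bound; that part of a forecast is a guess

1. part of the solid electrophile that has reacted (what has only dissolved counts as not reacted) at 15 h
2. share of the unused nucleophile that is free and not bound as protonated nucleophile, at 15 h

We keep the ledger on the solid electrophile, the limiting reagent. At the last readings its solid entry stands at 0% on Saturday and 0% on Sunday, so whatever isn't product has gone elsewhere or waits in solution. Saturday's product of 70% leaves a hole of 0.0420 M, and Sunday's 81% leaves 0.0418 M, about the same although the charges differ. These are readings, with their scatter.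

The protic impurity stands at 0.030 M in both recipes, so in our own reckoning each mole of it costs one mole of the solid electrophile charged. This gives w, the impurity's share: charged protic impurity over charged solid electrophile, 30.0% in the flask. The rest of Saturday's hole, 0.0120 M, we book as dissolved and unreacted at 12.0 h. Carried over at that size, it gives our estimate for the flask, 88.0% reacted. We leave the free share of nucleophile as a guess.

The forecast gives 65% reacted (57% to 73%) and 20% free (10% to 40%), reading the tails as “each product event removing a second nucleophile as protonated nucleophile”. Our figure for reacted is higher than its figure.

The flask gives 95.4% reacted and 51.9% free.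

    electrophile + nucleophile → acid set free + product (k = 2.20 L mol⁻¹ h⁻¹)
    nucleophile + acid set free ⇌ protonated nucleophile, settled at all times (K = 46000 L mol⁻¹)
    acid set free + free base ⇌ salt of the base, settled at all times (K = 5700 L mol⁻¹)
    solid electrophile ⇌ electrophile, rate k4*(cs4 - [electrophile]) while solid is left; crystals form when [electrophile] > cs4 (solubility = 0.0580 M, k = 2.80 h⁻¹)
    electrophile + protic impurity → quenched substrate (k = 25.0 L mol⁻¹ h⁻¹)

At 15.0 h the flask's books hold product 65.4%, quenched substrate 30.0% against a share w of 30.0%, and electrophile 4.58%, with solid electrophile at 0% and protic impurity down to 0.0974% of its charge. The neighbour charged with 0.450 equiv of nucleophile keeps the same w, so we book 30.0% as quenched, and its simulated entry reads 30.0%. Adding its product of 27.6% gives 57.6% reacted, against 57.6% simulated, and electrophile holds the remaining 42.4%.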